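**Assumption:** the target has no stereocentre and no stereogenic double bond, so it is made as the one achiral compound drawn; methyl orsellinate and N-methoxy-N-methylbutanamide are taken as catalogue chemicals.

**Retrosynthetic overview**
- Last bond: the depside ester C(=O)–O, from a ring-B acid (2-OH as benzyl ether, ketone as dioxolane) and a ring-A phenol (acid as benzyl ester); then acetal hydrolysis and one hydrogenolysis.
- Ring A (the only ring built): intermolecular Michael addition of dimethyl malonate to (E)-non-3-en-2-one, intramolecular Claisen closure, Br2 aromatisation to methyl olivetolate; then 4-O-benzyl / 2-O-methyl / ester exchange.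
- Ring B is bought as methyl orsellinate; the 2-oxopentyl chain is attached by Claisen-type acylation of its benzylic lithium anion with a butanoyl Weinreb amide.
- Ring order: ring A carbocycle first (steps 1–2); ring B is a purchased arene; a temporary dioxolane ring (step 11) is opened again in step 14.

**Route**

Step 1
Reactants: 1 dimethyl malonate; 2 (E)-non-3-en-2-one
Product: 4 methyl 2-hydroxy-4-oxo-6-pentylcyclohex-2-ene-1-carboxylate (racemic), via Michael adduct 3 (not isolated)
Conditions: NaOMe (1.1 equiv), MeOH, reflux; then 1 M aq. HCl, 0 °C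
Reagents that add atoms: none
Why: Intermolecular Michael addition of the malonate anion to the enone forges the C–C bond joining the two fragments, and the methyl-ketone enolate of 3 then closes ring A by intramolecular Claisen (Dieckmann-type) condensation; the two stereocentres of 4 form racemic and are erased in step 2.

Step 2
Reactants: 4 methyl 2-hydroxy-4-oxo-6-pentylcyclohex-2-ene-1-carboxylate
Product: 6 methyl 2,4-dihydroxy-6-pentylbenzoate (methyl olivetolate), via 3-bromo enol ester 5 (not isolated)
Conditions: Br2 (1.0 equiv), DMF, 0 °C; then 80 °C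
Reagents that add atoms: none
Why: Electrophilic bromination of the enolised 1,3-dione followed by thermal dehydrobromination and tautomerisation (oxidative aromatisation) gives the resorcinol ester, with one equivalent of Br2 to limit ring bromination.

Step 3
Reactants: 6 methyl 2,4-dihydroxy-6-pentylbenzoate
Product: 7 methyl 4-(benzyloxy)-2-hydroxy-6-pentylbenzoate
Conditions: BnBr (1.05 equiv), K2CO3 (1.1 equiv), acetone, reflux
Reagents that add atoms: benzyl bromide, BrCc1ccccc1
Why: Williamson etherification is selective for the 4-OH because the 2-OH is hydrogen-bonded to the ester carbonyl and far less nucleophilic.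

Step 4
Reactants: 7 methyl 4-(benzyloxy)-2-hydroxy-6-pentylbenzoate
Product: 8 methyl 4-(benzyloxy)-2-methoxy-6-pentylbenzoate
Conditions: MeI (3 equiv), K2CO3 (2 equiv), DMF, 60 °C
Reagents that add atoms: iodomethane, CI
Why: Williamson O-methylation of the remaining chelated phenol succeeds under more forcing conditions (polar aprotic solvent, heat, excess MeI).

Step 5
Reactants: 8 methyl 4-(benzyloxy)-2-methoxy-6-pentylbenzoate
Product: 9 4-(benzyloxy)-2-methoxy-6-pentylbenzoic acid
Conditions: KOH (5 equiv), DMSO/H2O 4:1, 100 °C; then 1 M aq. HCl, 0 °C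
Reagents that add atoms: potassium hydroxide, [K+].[OH-]
Why: Saponification of the doubly ortho-substituted ester is made practical by poorly solvated hydroxide in hot aqueous DMSO, and the aryl ethers are inert to base.

Step 6
Reactants: 9 4-(benzyloxy)-2-methoxy-6-pentylbenzoic acid
Product: 10 4-hydroxy-2-methoxy-6-pentylbenzoic acid
Conditions: H2 (1 atm), 10% Pd/C, EtOAc, rt
Reagents that add atoms: none
Why: Hydrogenolysis of the benzyl aryl ether frees the 4-OH without touching the acid or the methyl ether.

Step 7
Reactants: 10 4-hydroxy-2-methoxy-6-pentylbenzoic acid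
Product: 11 benzyl 4-hydroxy-2-methoxy-6-pentylbenzoate
Conditions: BnBr (1.05 equiv), KHCO3 (1.2 equiv), DMF, rt
Reagents that add atoms: benzyl bromide, BrCc1ccccc1
Why: Chemoselective SN2 O-alkylation of the carboxylate, since KHCO3 ionises the acid (pKa about 4) but not the phenol (pKa about 9).

Step 8
Reactants: 12 methyl 2,4-dihydroxy-6-methylbenzoate (methyl orsellinate)
Product: 13 methyl 2-hydroxy-4-methoxy-6-methylbenzoate
Conditions: MeI (1.05 equiv), K2CO3 (1.1 equiv), acetone, reflux
Reagents that add atoms: iodomethane, CI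
Why: Williamson methylation occurs selectively at the non-chelated 4-OH, the 2-OH being tied up in a hydrogen bond to the ester.

Step 9
Reactants: 13 methyl 2-hydroxy-4-methoxy-6-methylbenzoate
Product: 14 methyl 2-(benzyloxy)-4-methoxy-6-methylbenzoate
Conditions: BnBr (1.3 equiv), K2CO3 (2 equiv), DMF, 60 °C
Reagents that add atoms: benzyl bromide, BrCc1ccccc1
Why: Williamson benzylation of the chelated 2-OH under forcing conditions installs a protecting group that is removed in the final hydrogenolysis.

Step 10
Reactants: 14 methyl 2-(benzyloxy)-4-methoxy-6-methylbenzoate; 15 N-methoxy-N-methylbutanamide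
Product: 18 methyl 2-(benzyloxy)-4-methoxy-6-(2-oxopentyl)benzoate, via benzylic lithium 16 (not isolated), via tetrahedral lithium adduct 17 (not isolated)
Conditions: LiN(iPr)2 (1.2 equiv), THF, −78 °C; then 15 (1.3 equiv), −78 to −40 °C; AcOH, −78 °C
Reagents that add atoms: none
Why: Lateral lithiation of the ortho-toluate gives a vinylogous ester enolate that is C-acylated by the Weinreb amide in a crossed Claisen-type condensation, the chelated adduct 17 preventing over-addition until it collapses to the ketone on quench.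

Step 11
Reactants: 18 methyl 2-(benzyloxy)-4-methoxy-6-(2-oxopentyl)benzoate
Product: 19 methyl 2-(benzyloxy)-4-methoxy-6-[(2-propyl-1,3-dioxolan-2-yl)methyl]benzoate
Conditions: Me3SiOCH2CH2OSiMe3 (1.5 equiv), Me3SiOTf (5 mol%), CH2Cl2, −78 to −20 °C; pyridine quench
Reagents that add atoms: 1,2-bis(trimethylsilyloxy)ethane, C[Si](C)(C)OCCO[Si](C)(C)C
Why: Noyori acetalisation under aprotic low-temperature conditions protects the ketone so that it cannot close onto the carboxyl group (isocoumarin formation) or undergo Claisen cyclisation in steps 12 and 13.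

Step 12
Reactants: 19 methyl 2-(benzyloxy)-4-methoxy-6-[(2-propyl-1,3-dioxolan-2-yl)methyl]benzoate
Product: 20 2-(benzyloxy)-4-methoxy-6-[(2-propyl-1,3-dioxolan-2-yl)methyl]benzoic acid
Conditions: KOH (5 equiv), DMSO/H2O 4:1, 90 °C; then cold 1 M aq. HCl to pH 3–4, immediate extraction
Reagents that add atoms: potassium hydroxide, [K+].[OH-]
Why: Saponification of the hindered methyl ester leaves the base-stable dioxolane and ethers intact, and the brief cold, mildly acidic work-up does not hydrolyse the acetal.

Step 13
Reactants: 20 2-(benzyloxy)-4-methoxy-6-[(2-propyl-1,3-dioxolan-2-yl)methyl]benzoic acid; 11 benzyl 4-hydroxy-2-methoxy-6-pentylbenzoate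
Product: 22 benzyl 4-({2-(benzyloxy)-4-methoxy-6-[(2-propyl-1,3-dioxolan-2-yl)methyl]benzoyl}oxy)-2-methoxy-6-pentylbenzoate, via O-acylisourea 21 (not isolated)
Conditions: DCC (1.2 equiv), DMAP (0.2 equiv), CH2Cl2, 0 °C to rt
Reagents that add atoms: none
Why: Steglich esterification, in which O-acylisourea 21 passes the hindered acyl group through an acylpyridinium ion to the unhindered phenol of 11, the only free nucleophile present.

Step 14
Reactants: 22 benzyl 4-({2-(benzyloxy)-4-methoxy-6-[(2-propyl-1,3-dioxolan-2-yl)methyl]benzoyl}oxy)-2-methoxy-6-pentylbenzoate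
Product: 23 benzyl 4-{[2-(benzyloxy)-4-methoxy-6-(2-oxopentyl)benzoyl]oxy}-2-methoxy-6-pentylbenzoate
Conditions: 1 M aq. HCl/THF 1:4, rt
Reagents that add atoms: water, O
Why: Acid-catalysed acetal hydrolysis at room temperature releases the ketone under conditions that the hindered aryl ester and the benzyl ester tolerate.

Step 15
Reactants: 23 benzyl 4-{[2-(benzyloxy)-4-methoxy-6-(2-oxopentyl)benzoyl]oxy}-2-methoxy-6-pentylbenzoate
Product: 24 4-{[2-hydroxy-4-methoxy-6-(2-oxopentyl)benzoyl]oxy}-2-methoxy-6-pentylbenzoic acid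
Conditions: H2 (1 atm), 10% Pd/C, EtOAc, rt
Reagents that add atoms: none
Why: Hydrogenolysis cleaves the benzyl ester and the benzyl aryl ether in one operation, while the depside ester, the aliphatic ketone and the methyl ethers are inert to H2 over Pd/C at 1 atm.

**Compound list**
1 | dimethyl malonate | COC(=O)CC(=O)OC | starting material
2 | (E)-non-3-en-2-one | CCCCC/C=C/C(C)=O | starting material
3 | dimethyl 2-(2-oxononan-4-yl)malonate (racemic Michael adduct) | CCCCCC(CC(C)=O)C(C(=O)OC)C(=O)OC | intermediate (not isolated)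
4 | methyl 2-hydroxy-4-oxo-6-pentylcyclohex-2-ene-1-carboxylate (racemic) | CCCCCC1CC(=O)C=C(O)C1C(=O)OC | intermediate
5 | methyl 3-bromo-2-hydroxy-4-oxo-6-pentylcyclohex-2-ene-1-carboxylate (racemic) | CCCCCC1CC(=O)C(Br)=C(O)C1C(=O)OC | intermediate (not isolated)
6 | methyl 2,4-dihydroxy-6-pentylbenzoate | CCCCCc1cc(O)cc(O)c1C(=O)OC | intermediate
7 | methyl 4-(benzyloxy)-2-hydroxy-6-pentylbenzoate | CCCCCc1cc(OCc2ccccc2)cc(O)c1C(=O)OC | intermediate
8 | methyl 4-(benzyloxy)-2-methoxy-6-pentylbenzoate | CCCCCc1cc(OCc2ccccc2)cc(OC)c1C(=O)OC | intermediate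
9 | 4-(benzyloxy)-2-methoxy-6-pentylbenzoic acid | CCCCCc1cc(OCc2ccccc2)cc(OC)c1C(=O)O | intermediate
10 | 4-hydroxy-2-methoxy-6-pentylbenzoic acid | CCCCCc1cc(O)cc(OC)c1C(=O)O | intermediate
11 | benzyl 4-hydroxy-2-methoxy-6-pentylbenzoate | CCCCCc1cc(O)cc(OC)c1C(=O)OCc1ccccc1 | intermediate
12 | methyl 2,4-dihydroxy-6-methylbenzoate (methyl orsellinate) | COC(=O)c1c(C)cc(O)cc1O | starting material
13 | methyl 2-hydroxy-4-methoxy-6-methylbenzoate | COC(=O)c1c(C)cc(OC)cc1O | intermediate
14 | methyl 2-(benzyloxy)-4-methoxy-6-methylbenzoate | COC(=O)c1c(C)cc(OC)cc1OCc1ccccc1 | intermediate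
15 | N-methoxy-N-methylbutanamide | CCCC(=O)N(C)OC | starting material
16 | methyl 2-(benzyloxy)-6-(lithiomethyl)-4-methoxybenzoate | [Li]Cc1cc(OC)cc(OCc2ccccc2)c1C(=O)OC | intermediate (not isolated)
17 | methyl 2-(benzyloxy)-6-{2-(lithiooxy)-2-[methoxy(methyl)amino]pentyl}-4-methoxybenzoate (racemic) | CCCC(O[Li])(Cc1cc(OC)cc(OCc2ccccc2)c1C(=O)OC)N(C)OC | intermediate (not isolated)
18 | methyl 2-(benzyloxy)-4-methoxy-6-(2-oxopentyl)benzoate | CCCC(=O)Cc1cc(OC)cc(OCc2ccccc2)c1C(=O)OC | intermediate
19 | methyl 2-(benzyloxy)-4-methoxy-6-[(2-propyl-1,3-dioxolan-2-yl)methyl]benzoate | CCCC1(Cc2cc(OC)cc(OCc3ccccc3)c2C(=O)OC)OCCO1 | intermediate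
20 | 2-(benzyloxy)-4-methoxy-6-[(2-propyl-1,3-dioxolan-2-yl)methyl]benzoic acid | CCCC1(Cc2cc(OC)cc(OCc3ccccc3)c2C(=O)O)OCCO1 | intermediate
21 | N,N'-dicyclohexyl-O-{2-(benzyloxy)-4-methoxy-6-[(2-propyl-1,3-dioxolan-2-yl)methyl]benzoyl}isourea | CCCC1(Cc2cc(OC)cc(OCc3ccccc3)c2C(=O)OC(=NC2CCCCC2)NC2CCCCC2)OCCO1 | intermediate (not isolated)
22 | benzyl 4-({2-(benzyloxy)-4-methoxy-6-[(2-propyl-1,3-dioxolan-2-yl)methyl]benzoyl}oxy)-2-methoxy-6-pentylbenzoate | CCCCCc1cc(OC(=O)c2c(OCc3ccccc3)cc(OC)cc2CC2(CCC)OCCO2)cc(OC)c1C(=O)OCc1ccccc1 | intermediate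
23 | benzyl 4-{[2-(benzyloxy)-4-methoxy-6-(2-oxopentyl)benzoyl]oxy}-2-methoxy-6-pentylbenzoate | CCCCCc1cc(OC(=O)c2c(OCc3ccccc3)cc(OC)cc2CC(=O)CCC)cc(OC)c1C(=O)OCc1ccccc1 | intermediate
24 | 4-{[2-hydroxy-4-methoxy-6-(2-oxopentyl)benzoyl]oxy}-2-methoxy-6-pentylbenzoic acid (achiral) | CCCCCc1cc(OC(=O)c2c(O)cc(OC)cc2CC(=O)CCC)cc(OC)c1C(=O)O | target

**Step count:** 15 steps in total. Longest linear sequence: 10 steps (steps 1–7, then 13–15, from dimethyl malonate and non-3-en-2-one); the ring-B branch is 5 steps (8–12) before the convergence.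

**Three steps most likely to fail, with fallbacks**

Step 10 (benzylic acylation). The lithium species 16 may only deprotonate amide 15 or condense with its own ester, returning 14. The fallback sets out from 14 and swaps the acyl donor for an aldehyde, which adds much faster. The same anion (LiN(iPr)2, THF, −78 °C) is added to butanal in an aldol-type addition and allowed to warm, so that the alkoxide lactonises to racemic 8-(benzyloxy)-6-methoxy-3-propyl-3,4-dihydro-1H-isochromen-1-one F1. The lactone is opened with KOH in aqueous MeOH and the potassium carboxylate is methylated with MeI in DMF to give racemic methyl 2-(benzyloxy)-6-(2-hydroxypentyl)-4-methoxybenzoate F2. This is oxidised at once with Dess–Martin periodinane/NaHCO3 in CH2Cl2 and comes back to the route at ketone 18; the carbinol stereocentre is destroyed there.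

Step 11 (acetalisation). The Lewis acid may instead drive the keto ester to the isocoumarin, or the acetal may not form. The fallback sets out from 18 and does without ketone protection. The methyl ester is cleaved by SN2 demethylation (LiI, EtOAc, reflux, then dilute acid), which avoids the basic conditions that would trigger Claisen cyclisation, giving 2-(benzyloxy)-4-methoxy-6-(2-oxopentyl)benzoic acid F3. This keto acid is condensed directly with phenol 11 using DCC alone in toluene at rt, with no DMAP or other base so that the ketone is not enolised onto the activated carboxyl. The fallback comes back to the route at 23, skipping steps 12–14.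

Step 13 (depside esterification). The doubly ortho-substituted O-acylisourea 21 may rearrange to the N-acylurea faster than it acylates the phenol. The fallback sets out from acid 20 and uses a preformed, isolable acyl halide. Cyanuric fluoride and pyridine in CH2Cl2 at −10 °C give 2-(benzyloxy)-4-methoxy-6-[(2-propyl-1,3-dioxolan-2-yl)methyl]benzoyl fluoride F4 under conditions the dioxolane tolerates. F4 is then treated with the caesium phenoxide of 11 (Cs2CO3, MeCN, rt) and comes back to the route at 22.

**Further compounds**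
F1 | step 10 | 8-(benzyloxy)-6-methoxy-3-propyl-3,4-dihydro-1H-isochromen-1-one (racemic) | CCCC1Cc2cc(OC)cc(OCc3ccccc3)c2C(=O)O1
F2 | step 10 | methyl 2-(benzyloxy)-6-(2-hydroxypentyl)-4-methoxybenzoate (racemic) | CCCC(O)Cc1cc(OC)cc(OCc2ccccc2)c1C(=O)OC
F3 | step 11 | 2-(benzyloxy)-4-methoxy-6-(2-oxopentyl)benzoic acid | CCCC(=O)Cc1cc(OC)cc(OCc2ccccc2)c1C(=O)O
F4 | step 13 | 2-(benzyloxy)-4-methoxy-6-[(2-propyl-1,3-dioxolan-2-yl)methyl]benzoyl fluoride | CCCC1(Cc2cc(OC)cc(OCc3ccccc3)c2C(F)=O)OCCO1
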